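**Retrosynthetic overview**
- Last bond: the amide, from a free (2S,3S,4R,6E)-aminotriol and (2R)-2-hydroxypentacosanoic acid; the acid is built by three Kochi couplings (C7+C6+C6+C3) and a copper-catalysed opening of methyl (R)-glycidate.
- C4–C5 bond, the C4 carbinol and the (E)-C6=C7 alkene: allylboration of a serine-derived α-silyloxy aldehyde by an α-chiral allylboronate.
- Key step: the allylboronate comes from a stereospecific 1,2-shift of a vinyl group from boron to carbon in a lithiated-carbamate/vinylboronate complex (forms C6–C7, sets the boron-bearing centre).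
- The C1–C4 aldehyde comes from Garner's aldehyde by a proposed new Rh-catalysed silylformylation (forms C3–C4, sets C3).
- Rings: the trans-cyclopropane, the only ring of the target, is made first (Charette cyclopropanation of (E)-hept-2-en-1-ol); the oxazolidine is a temporary ring, closed on serine and opened in the global deprotection.

Assumption: the SMILES is read as the (2R)-2-hydroxypentacosanoyl amide (23 carbons before the carbinol carbon) of a (2S,3S,4R,6E) base carrying a trans-(1S,2S)-cyclopropane; (+)-sparteine, the Charette dioxaborolane and vinylboronic acid pinacol ester are bought.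

**Route**

Step 1
Reactants: 1 4-chlorobutan-1-ol
Product: 2 4-chlorobutyl N,N-di(propan-2-yl)carbamate
Conditions: iPr2NCOCl, Et3N, CH2Cl2, reflux
Reagents that add atoms: N,N-diisopropylcarbamoyl chloride CC(C)N(C(C)C)C(Cl)=O
Why: O-carbamoylation (acyl substitution) installs the Hoppe carbamate that later directs lithiation and serves as leaving group; triethylamine is too weak to cyclise the chloro alcohol to tetrahydrofuran.

Step 2
Reactants: 3 (E)-hept-2-en-1-ol
Product: 4 [(1S,2S)-2-butylcyclopropyl]methanol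
Conditions: Et2Zn, CH2I2, DME, CH2Cl2, −10 °C (Zn(CH2I)2·DME); (4R,5R)-2-butyl-N,N,N′,N′-tetramethyl-1,3,2-dioxaborolane-4,5-dicarboxamide (1.2 equiv), −10 °C → rt
Reagents that add atoms: diiodomethane ICI
Why: Charette asymmetric Simmons–Smith cyclopropanation; the zinc alkoxide bound to the (4R,5R)-dioxaborolane delivers CH2 stereospecifically to one face of the (E)-alkene, giving the trans-(1S,2S) ring (same sense as the (2S,3S) product from cinnamyl alcohol with this ligand).

Step 3
Reactants: 4 [(1S,2S)-2-butylcyclopropyl]methanol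
Product: 5 (1S,2S)-1-(bromomethyl)-2-butylcyclopropane
Conditions: CBr4, PPh3, CH2Cl2, 0 °C
Reagents that add atoms: carbon tetrabromide BrC(Br)(Br)Br
Why: Appel bromination proceeds by SN2 on the oxyphosphonium ion, so no cyclopropylcarbinyl cation forms and the ring and its stereocentres stay intact.

Step 4
Reactants: 2 4-chlorobutyl N,N-di(propan-2-yl)carbamate; 5 (1S,2S)-1-(bromomethyl)-2-butylcyclopropane
Product: 7 5-[(1S,2S)-2-butylcyclopropyl]pentyl N,N-di(propan-2-yl)carbamate, via carbamate Grignard reagent 6 (not isolated)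
Conditions: 2, Mg, LiCl, I2 (cat.), THF, 45 °C; then 5, Li2CuCl4 (5 mol%), NMP, THF, 0 °C → rt
Reagents that add atoms: none
Why: Kochi-type copper-catalysed sp3–sp3 Grignard coupling is SN2-like at the primary bromide (no radical ring opening of the cyclopropylmethyl unit), and the hindered diisopropylcarbamate is inert to the Grignard function.

Step 5
Reactants: 7 5-[(1S,2S)-2-butylcyclopropyl]pentyl N,N-di(propan-2-yl)carbamate
Product: 10 2-[(3S)-7-[(1S,2S)-2-butylcyclopropyl]hept-1-en-3-yl]-4,4,5,5-tetramethyl-1,3,2-dioxaborolane, via lithiated carbamate 8 (not isolated), via vinyl boronate complex 9 (not isolated)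
Conditions: s-BuLi, (+)-sparteine, Et2O, −78 °C, 5 h; CH2=CHBpin, −78 °C, 1 h; MgBr2·OEt2, −78 → 35 °C, 12 h
Reagents that add atoms: vinylboronic acid pinacol ester C=CB1OC(C)(C)C(C)(C)O1
Why: Hoppe–Aggarwal lithiation–borylation (key step): (+)-sparteine-directed removal of the pro-R proton gives configurationally stable (R)-8, borylation occurs with retention, and the vinyl group then shifts 1,2 from boron to carbon anti to the departing carbamate (inversion), which forms C6–C7 and sets the (S)-boron-bearing centre.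

Step 6
Reactants: 11 L-serine
Product: 13 methyl N-(tert-butoxycarbonyl)-L-serinate, via methyl L-serinate hydrochloride 12 (not isolated)
Conditions: SOCl2, MeOH, 0 °C → reflux; evaporate; Boc2O, Et3N, CH2Cl2, 0 °C → rt
Reagents that add atoms: methanol CO; di-tert-butyl dicarbonate CC(C)(C)OC(=O)OC(=O)OC(C)(C)C
Why: Acid-mediated esterification followed by N-acylation with Boc2O, neither of which touches the α-stereocentre.

Step 7
Reactants: 13 methyl N-(tert-butoxycarbonyl)-L-serinate
Product: 14 3-tert-butyl 4-methyl (4S)-2,2-dimethyl-1,3-oxazolidine-3,4-dicarboxylate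
Conditions: Me2C(OMe)2, BF3·OEt2 (cat.), acetone, rt
Reagents that add atoms: 2,2-dimethoxypropane COC(C)(C)OC
Why: Acid-catalysed transacetalisation closes the N,O-isopropylidene (oxazolidine) ring and masks NH and OH together.

Step 8
Reactants: 14 3-tert-butyl 4-methyl (4S)-2,2-dimethyl-1,3-oxazolidine-3,4-dicarboxylate
Product: 15 tert-butyl (4S)-4-formyl-2,2-dimethyl-1,3-oxazolidine-3-carboxylate
Conditions: iBu2AlH, toluene, −78 °C; MeOH, aq. potassium sodium tartrate
Reagents that add atoms: none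
Why: Partial ester reduction stops at the tetrahedral aluminium hemiacetal at −78 °C and gives Garner's aldehyde without epimerisation.

Step 9
Reactants: 15 tert-butyl (4S)-4-formyl-2,2-dimethyl-1,3-oxazolidine-3-carboxylate
Product: 16 tert-butyl (4S)-4-[(1S)-1-[dimethyl(phenyl)silyl]oxy-2-oxoethyl]-2,2-dimethyl-1,3-oxazolidine-3-carboxylate
Conditions: PhMe2SiH (1.05 equiv), CO (17 bar), [Rh(cod)Cl]2 (1 mol%), THF, 23 °C
Reagents that add atoms: dimethylphenylsilane C[SiH](C)c1ccccc1; carbon monoxide [C-]#[O+]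
Why: Proposed new method: silylformylation of the aldehyde C=O of 15, in which a silyl–rhodium species adds across the carbonyl (Si to O, Rh to C), CO inserts into the Rh–C bond with retention and Si–H hydrogenolysis releases the α-silyloxy aldehyde, so one step forms C3–C4, masks O3 and sets C3 as S because the bulky rhodium nucleophile attacks anti to the ring nitrogen (Felkin–Anh, the face vinylmagnesium bromide uses on this aldehyde); closest known reaction type: rhodium- and cobalt-carbonyl-catalysed silylformylation of simple achiral aldehydes, here extended to an α-amino aldehyde with substrate-controlled induction.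

Step 10
Reactants: 10 2-[(3S)-7-[(1S,2S)-2-butylcyclopropyl]hept-1-en-3-yl]-4,4,5,5-tetramethyl-1,3,2-dioxaborolane; 16 tert-butyl (4S)-4-[(1S)-1-[dimethyl(phenyl)silyl]oxy-2-oxoethyl]-2,2-dimethyl-1,3-oxazolidine-3-carboxylate
Product: 19 tert-butyl (4S)-4-[(1S,2R,4E)-9-[(1S,2S)-2-butylcyclopropyl]-1-[dimethyl(phenyl)silyl]oxy-2-hydroxynon-4-en-1-yl]-2,2-dimethyl-1,3-oxazolidine-3-carboxylate, via butyl boronate complex 17 (not isolated), via allyl borinic ester 18 (not isolated)
Conditions: 10 (1.2 equiv), n-BuLi, THF, −78 °C; (CF3CO)2O, −78 °C; then 16, −78 °C, 4 h; aq. NaHCO3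
Reagents that add atoms: none
Why: Aggarwal-type allylboration through the in situ borinic ester in a closed chair transition state: the α-substituent sits equatorial, which gives the (E)-C6=C7 alkene, and boron and the new C4–C5 bond stay on the same face of the allyl unit, so (S)-10 gives (4R), the 3,4-anti adduct that the α-silyloxy aldehyde itself prefers (matched pair).

Step 11
Reactants: 19 tert-butyl (4S)-4-[(1S,2R,4E)-9-[(1S,2S)-2-butylcyclopropyl]-1-[dimethyl(phenyl)silyl]oxy-2-hydroxynon-4-en-1-yl]-2,2-dimethyl-1,3-oxazolidine-3-carboxylate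
Product: 20 (2S,3S,4R,6E)-2-amino-11-[(1S,2S)-2-butylcyclopropyl]undec-6-ene-1,3,4-triol
Conditions: 3 M aq. HCl/MeOH (1:4), rt; then aq. NaHCO3
Reagents that add atoms: none
Why: Acid solvolysis removes the silyl ether, the N,O-acetonide and the Boc group in one operation, while the isolated (E)-alkene and the dialkylcyclopropane are stable to dilute HCl at room temperature.

Step 12
Reactants: 21 1-bromoheptane; 22 1-bromo-6-chlorohexane
Product: 24 1-chlorotridecane, via heptylmagnesium bromide 23 (not isolated)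
Conditions: 21, Mg, THF, 40 °C; then 22, Li2CuCl4 (2 mol%), THF, 0 °C
Reagents that add atoms: none
Why: Kochi copper-catalysed Grignard coupling is much faster at C–Br than at C–Cl, so the chloride end survives as the handle for the next Grignard reagent.

Step 13
Reactants: 24 1-chlorotridecane; 22 1-bromo-6-chlorohexane
Product: 26 1-chlorononadecane, via tridecylmagnesium chloride 25 (not isolated)
Conditions: 24, Mg, I2 (cat.), THF, reflux; then 22, Li2CuCl4 (2 mol%), THF, 0 °C → rt
Reagents that add atoms: none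
Why: Second Kochi coupling, again selective for bromide over chloride.

Step 14
Reactants: 26 1-chlorononadecane; 27 1-bromo-3-chloropropane
Product: 29 1-chlorodocosane, via nonadecylmagnesium chloride 28 (not isolated)
Conditions: 26, Mg, I2 (cat.), THF, reflux; then 27, Li2CuCl4 (2 mol%), THF, 0 °C → rt
Reagents that add atoms: none
Why: Third Kochi coupling with the same bromide-over-chloride selectivity completes the C22 chain.

Step 15
Reactants: 29 1-chlorodocosane; 30 methyl (2R)-oxirane-2-carboxylate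
Product: 33 (2R)-2-hydroxypentacosanoic acid, via docosylmagnesium chloride 31 (not isolated), via methyl (2R)-2-hydroxypentacosanoate 32 (not isolated)
Conditions: 29, Mg, I2 (cat.), THF, reflux; then 30, CuBr·SMe2 (10 mol%), THF, −40 °C; then LiOH, THF/H2O, 40 °C; 1 M HCl
Reagents that add atoms: lithium hydroxide [Li+].[OH-]
Why: Copper-catalysed SN2 opening of the glycidate at the unsubstituted C3 leaves the (R)-C2–O bond untouched, and the α-hydroxy ester is saponified in the same flask.

Step 16
Reactants: 20 (2S,3S,4R,6E)-2-amino-11-[(1S,2S)-2-butylcyclopropyl]undec-6-ene-1,3,4-triol; 33 (2R)-2-hydroxypentacosanoic acid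
Product: 35 (2R)-N-[(2S,3S,4R,6E)-11-[(1S,2S)-2-butylcyclopropyl]-1,3,4-trihydroxyundec-6-en-2-yl]-2-hydroxypentacosanamide, via hydroxybenzotriazolyl ester 34 (not isolated)
Conditions: EDC, HOBt, THF/DMF, 45 °C
Reagents that add atoms: none
Why: Carbodiimide/HOBt amide coupling; the primary amine is far more nucleophilic than the hydroxyl groups, so N-acylation is chemoselective and the α-hydroxy active ester does not epimerise.

**Compound list**
1 | 4-chlorobutan-1-ol | OCCCCCl | starting material
2 | 4-chlorobutyl N,N-di(propan-2-yl)carbamate | CC(C)N(C(C)C)C(=O)OCCCCCl | intermediate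
3 | (E)-hept-2-en-1-ol | CCCC/C=C/CO | starting material
4 | [(1S,2S)-2-butylcyclopropyl]methanol | OC[C@H]1C[C@@H]1CCCC | intermediate
5 | (1S,2S)-1-(bromomethyl)-2-butylcyclopropane | BrC[C@H]1C[C@@H]1CCCC | intermediate
6 | 4-[di(propan-2-yl)carbamoyloxy]butylmagnesium chloride | CC(C)N(C(C)C)C(=O)OCCCC[Mg]Cl | intermediate
7 | 5-[(1S,2S)-2-butylcyclopropyl]pentyl N,N-di(propan-2-yl)carbamate | CC(C)N(C(C)C)C(=O)OCCCCC[C@H]1C[C@@H]1CCCC | intermediate
8 | (1R)-5-[(1S,2S)-2-butylcyclopropyl]-1-lithiopentyl N,N-di(propan-2-yl)carbamate | CC(C)N(C(C)C)C(=O)O[C@H]([Li])CCCC[C@H]1C[C@@H]1CCCC | intermediate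
9 | lithium vinyl boronate complex of 8 with vinylboronic acid pinacol ester | [Li+].CC(C)N(C(C)C)C(=O)O[C@@H](CCCC[C@H]1C[C@@H]1CCCC)[B-]2(C=C)OC(C)(C)C(C)(C)O2 | intermediate
10 | 2-[(3S)-7-[(1S,2S)-2-butylcyclopropyl]hept-1-en-3-yl]-4,4,5,5-tetramethyl-1,3,2-dioxaborolane | C=C[C@H](CCCC[C@H]1C[C@@H]1CCCC)B2OC(C)(C)C(C)(C)O2 | intermediate
11 | L-serine | N[C@@H](CO)C(=O)O | starting material
12 | methyl L-serinate hydrochloride | [Cl-].COC(=O)[C@@H]([NH3+])CO | intermediate
13 | methyl N-(tert-butoxycarbonyl)-L-serinate | COC(=O)[C@@H](NC(=O)OC(C)(C)C)CO | intermediate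
14 | 3-tert-butyl 4-methyl (4S)-2,2-dimethyl-1,3-oxazolidine-3,4-dicarboxylate | CC(C)(C)OC(=O)N1[C@H](C(=O)OC)COC1(C)C | intermediate
15 | tert-butyl (4S)-4-formyl-2,2-dimethyl-1,3-oxazolidine-3-carboxylate | CC(C)(C)OC(=O)N1[C@H](C=O)COC1(C)C | intermediate
16 | tert-butyl (4S)-4-[(1S)-1-[dimethyl(phenyl)silyl]oxy-2-oxoethyl]-2,2-dimethyl-1,3-oxazolidine-3-carboxylate | CC(C)(C)OC(=O)N1[C@H]([C@H](O[Si](C)(C)c2ccccc2)C=O)COC1(C)C | intermediate
17 | lithium butyl boronate complex of 10 | [Li+].C=C[C@H](CCCC[C@H]1C[C@@H]1CCCC)[B-]2(CCCC)OC(C)(C)C(C)(C)O2 | intermediate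
18 | 2,3-dimethyl-3-(trifluoroacetoxy)butan-2-yl butyl[(3S)-7-[(1S,2S)-2-butylcyclopropyl]hept-1-en-3-yl]borinate | C=C[C@H](CCCC[C@H]1C[C@@H]1CCCC)B(CCCC)OC(C)(C)C(C)(C)OC(=O)C(F)(F)F | intermediate
19 | tert-butyl (4S)-4-[(1S,2R,4E)-9-[(1S,2S)-2-butylcyclopropyl]-1-[dimethyl(phenyl)silyl]oxy-2-hydroxynon-4-en-1-yl]-2,2-dimethyl-1,3-oxazolidine-3-carboxylate | CC(C)(C)OC(=O)N1[C@H]([C@H](O[Si](C)(C)c2ccccc2)[C@H](O)C/C=C/CCCC[C@H]3C[C@@H]3CCCC)COC1(C)C | intermediate
20 | (2S,3S,4R,6E)-2-amino-11-[(1S,2S)-2-butylcyclopropyl]undec-6-ene-1,3,4-triol | N[C@@H](CO)[C@H](O)[C@H](O)C/C=C/CCCC[C@H]1C[C@@H]1CCCC | intermediate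
21 | 1-bromoheptane | CCCCCCCBr | starting material
22 | 1-bromo-6-chlorohexane | ClCCCCCCBr | starting material
23 | heptylmagnesium bromide | CCCCCCC[Mg]Br | intermediate
24 | 1-chlorotridecane | CCCCCCCCCCCCCCl | intermediate
25 | tridecylmagnesium chloride | CCCCCCCCCCCCC[Mg]Cl | intermediate
26 | 1-chlorononadecane | CCCCCCCCCCCCCCCCCCCCl | intermediate
27 | 1-bromo-3-chloropropane | ClCCCBr | starting material
28 | nonadecylmagnesium chloride | CCCCCCCCCCCCCCCCCCC[Mg]Cl | intermediate
29 | 1-chlorodocosane | CCCCCCCCCCCCCCCCCCCCCCCl | intermediate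
30 | methyl (2R)-oxirane-2-carboxylate | COC(=O)[C@H]1CO1 | starting material
31 | docosylmagnesium chloride | CCCCCCCCCCCCCCCCCCCCCC[Mg]Cl | intermediate
32 | methyl (2R)-2-hydroxypentacosanoate | CCCCCCCCCCCCCCCCCCCCCCC[C@@H](O)C(=O)OC | intermediate
33 | (2R)-2-hydroxypentacosanoic acid | CCCCCCCCCCCCCCCCCCCCCCC[C@@H](O)C(=O)O | intermediate
34 | benzotriazol-1-yl (2R)-2-hydroxypentacosanoate | CCCCCCCCCCCCCCCCCCCCCCC[C@@H](O)C(=O)On1nnc2ccccc12 | intermediate
35 | (2R)-N-[(2S,3S,4R,6E)-11-[(1S,2S)-2-butylcyclopropyl]-1,3,4-trihydroxyundec-6-en-2-yl]-2-hydroxypentacosanamide | CCCCCCCCCCCCCCCCCCCCCCC[C@@H](O)C(=O)N[C@@H](CO)[C@H](O)[C@H](O)C/C=C/CCCC[C@H]1C[C@@H]1CCCC | target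

**Totals**
Total steps: 16. Longest linear sequence: 7 steps (3 → 4 → 5 → 7 → 10 → 19 → 20 → 35; the serine branch 11 → 13 → 14 → 15 → 16 → 19 → 20 → 35 is equally long).

**Steps most likely to fail**

Step 9 (the proposed new silylformylation). Possible failures are plain hydrosilylation of the aldehyde, a chelation-controlled syn product, or β-hydride loss at the α-silyloxyalkyl–rhodium stage eroding C2. The fallback uses known chemistry, sets out from 15 and comes back at 16. CH2=CHMgBr in THF at −78 °C (Felkin addition, anti:syn about 6:1, separable) gives tert-butyl (4S)-4-[(1R)-1-hydroxyprop-2-en-1-yl]-2,2-dimethyl-1,3-oxazolidine-3-carboxylate F1. PhMe2SiCl/imidazole in DMF gives tert-butyl (4S)-4-[(1R)-1-[dimethyl(phenyl)silyl]oxyprop-2-en-1-yl]-2,2-dimethyl-1,3-oxazolidine-3-carboxylate F2. Ozonolysis (O3, CH2Cl2, −78 °C, then PPh3) returns to 16.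

Step 10 (allylboration). The α-silyloxy aldehyde can epimerise, and E/Z or C4 selectivity may drop. The fallback separates carbinol formation from alkene formation, sets out from 16 and 5 and comes back at 19. (+)-Ipc2B(allyl) (from (−)-α-pinene), Et2O, −78 °C, then NaBO3 work-up, converts 16 into tert-butyl (4S)-4-[(1S,2R)-1-[dimethyl(phenyl)silyl]oxy-2-hydroxypent-4-en-1-yl]-2,2-dimethyl-1,3-oxazolidine-3-carboxylate F3. Pent-4-enylmagnesium bromide with Li2CuCl4 converts 5 into (1S,2S)-1-butyl-2-(hex-5-en-1-yl)cyclopropane F4. Cross-metathesis of F3 with excess F4 using RuCl2(=CHPh)(PCy3)(H2IMes) (second-generation Grubbs catalyst) in CH2Cl2 at 40 °C gives 19 as the major (E)-isomer after chromatography.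

Step 4 (Grignard formation next to a carbamate and coupling at a cyclopropylmethyl bromide). Possible failures are self-attack of the Grignard reagent on the carbamate and ring opening of the bromide. The fallback keeps the carbonyl group out of the organometallic, sets out from 5 and comes back at 7. But-3-enylmagnesium bromide with Li2CuCl4 in THF gives (1S,2S)-1-butyl-2-(pent-4-en-1-yl)cyclopropane F5. 9-BBN, then NaOH/H2O2, gives 5-[(1S,2S)-2-butylcyclopropyl]pentan-1-ol F6. iPr2NCOCl/Et3N returns to 7.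

Further compounds
F1 | step 9 | tert-butyl (4S)-4-[(1R)-1-hydroxyprop-2-en-1-yl]-2,2-dimethyl-1,3-oxazolidine-3-carboxylate | CC(C)(C)OC(=O)N1[C@H]([C@H](O)C=C)COC1(C)C
F2 | step 9 | tert-butyl (4S)-4-[(1R)-1-[dimethyl(phenyl)silyl]oxyprop-2-en-1-yl]-2,2-dimethyl-1,3-oxazolidine-3-carboxylate | CC(C)(C)OC(=O)N1[C@H]([C@H](O[Si](C)(C)c2ccccc2)C=C)COC1(C)C
F3 | step 10 | tert-butyl (4S)-4-[(1S,2R)-1-[dimethyl(phenyl)silyl]oxy-2-hydroxypent-4-en-1-yl]-2,2-dimethyl-1,3-oxazolidine-3-carboxylate | CC(C)(C)OC(=O)N1[C@H]([C@H](O[Si](C)(C)c2ccccc2)[C@H](O)CC=C)COC1(C)C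
F4 | step 10 | (1S,2S)-1-butyl-2-(hex-5-en-1-yl)cyclopropane | C=CCCCC[C@H]1C[C@@H]1CCCC
F5 | step 4 | (1S,2S)-1-butyl-2-(pent-4-en-1-yl)cyclopropane | C=CCCC[C@H]1C[C@@H]1CCCC
F6 | step 4 | 5-[(1S,2S)-2-butylcyclopropyl]pentan-1-ol | OCCCCC[C@H]1C[C@@H]1CCCC
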